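The quinone ring is cut at C2–C3, the bond joining the henicosyl-bearing and methyl-bearing carbons. These two atoms are the α-carbons of the ring carbonyls C1 and C4, so the bond is the central bond of a 1,4-dicarbonyl unit and can be made by oxidative coupling of two enol carbons of like (nucleophilic) polarity. The precursor is acyclic: the bis(silyl enol ether) of a cis-ene-1,4-dione, itself unmasked from a 2,5-dialkyl-3-methoxyfuran. Oxidation with (NH4)2Ce(NO3)6 should, in one operation, close the six-membered carbocycle, let it aromatise to the hydroquinone and oxidise this to the quinone; the furan oxygen bridge is thus exchanged for a C–C bond on the opposite flank.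

Key step: step 5

Assumption: 3-methoxyfuran is treated as a purchasable building block; the two outer enol ether double bonds of 6 are expected as E/Z mixtures, which is without consequence because both carbons become sp2 in the product.

Step 1
Reactants: 1 3-methoxyfuran; 2 1-bromodocosane
Product: 3 2-docosyl-3-methoxyfuran
Conditions: n-BuLi, THF, −78 → 0 °C; then 2, DMPU, 0 °C → rt; base-washed work-up
Reagents that add atoms: none
Why: Directed α-lithiation at C2, the position flanked by the ring oxygen and the methoxy group, followed by SN2 alkylation of the 2-furyllithium with the primary bromide (furan metalation–alkylation).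

Step 2
Reactants: 3 2-docosyl-3-methoxyfuran
Product: 4 2-docosyl-5-ethyl-3-methoxyfuran
Conditions: n-BuLi, THF, −78 → 0 °C; then EtI, −78 °C → rt
Reagents that add atoms: iodoethane, CCI
Why: The remaining α-position C5 is the most acidic ring C–H of a 2-alkylfuran, so a second α-lithiation and SN2 ethylation should be regioselective (furan metalation–alkylation).

Step 3
Reactants: 4 2-docosyl-5-ethyl-3-methoxyfuran
Product: 5 (4E)-5-methoxyoctacos-4-ene-3,6-dione
Conditions: dimethyldioxirane (1.05 equiv) in acetone, CH2Cl2, −78 → −20 °C, dark; used without delay
Reagents that add atoms: dimethyldioxirane, CC1(C)OO1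
Why: Oxidative ring opening of a furan: oxygen-atom transfer to the electron-rich ring gives an epoxide that opens to the ene-1,4-dione, and the former ring enforces the cis arrangement of the two carbonyl carbons (4E by the sequence rules, because the methoxy group outranks C6).

Step 4
Reactants: 5 (4E)-5-methoxyoctacos-4-ene-3,6-dione
Product: 6 (4E)-5-methoxy-3,6-bis(trimethylsilyloxy)octacosa-2,4,6-triene
Conditions: LiN(iPr)2 (2.4 equiv), Me3SiCl (5 equiv) premixed, THF, −78 °C, slow addition of 5; then Et3N, pentane, filtration, concentration; used crude
Reagents that add atoms: chlorotrimethylsilane, C[Si](C)(C)Cl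
Why: Kinetic enolisation with in-situ silyl chloride quench: only the outer CH2 groups C2 and C7 carry enolisable hydrogens because C4 and C5 are sp2, and immediate O-silylation keeps each enolate from adding to unreacted enedione, so the central double bond keeps its geometry.

Step 5
Reactants: 6 (4E)-5-methoxy-3,6-bis(trimethylsilyloxy)octacosa-2,4,6-triene
Product: 9 2-henicosyl-6-methoxy-3-methyl-1,4-benzoquinone, via cyclic ene-dione 7 (not isolated), via hydroquinone 8 (not isolated)
Conditions: (NH4)2Ce(NO3)6 (4.5 equiv), NaHCO3, MeCN/CH2Cl2, −30 °C → rt; then H2O
Reagents that add atoms: none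
Why: Tetravalent cerium removes one electron from one silyl enol ether of the electron-rich triene, the resulting radical cation bonds through its α-carbon (C2) to the nucleophilic β-carbon (C7) of the other enol ether, and a second electron transfer with loss of both silyl groups gives ene-dione 7. Compound 7 is the keto tautomer of hydroquinone 8, so enolisation aromatises it, and two further equivalents of oxidant take 8 to quinone 9. The closest known reaction type is the oxidative coupling of silyl enol ethers or ketone bis-enolates to 1,4-diketones, used here in its intramolecular form, followed by the standard oxidation of a hydroquinone by (NH4)2Ce(NO3)6. The six-membered carbocycle closes 6-endo-trig with respect to the accepting enol ether, between the termini of a hexatriene whose central C4=C5 bond holds them cis. No stereocentre has to be controlled, since the two sp3 centres of 7 are erased on aromatisation. The step needs ring closure to outrun desilylation, nitrate capture and 5-exo attack: the cis geometry inherited from the furan keeps C2 and C7 within bonding distance, the polarity match directs the radical cation to C7 and not to the oxygen-bearing C6, and C4 and C5 carry no enolisable hydrogen, so no other enol ether can form or couple.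

Compound list
1 | 3-methoxyfuran | COc1ccoc1 | starting material
2 | 1-bromodocosane | CCCCCCCCCCCCCCCCCCCCCCBr | starting material
3 | 2-docosyl-3-methoxyfuran | CCCCCCCCCCCCCCCCCCCCCCc1occc1OC | intermediate
4 | 2-docosyl-5-ethyl-3-methoxyfuran | CCCCCCCCCCCCCCCCCCCCCCc1oc(CC)cc1OC | intermediate
5 | (4E)-5-methoxyoctacos-4-ene-3,6-dione (carbonyl carbons C3 and C6 cis) | CCC(=O)/C=C(/OC)C(=O)CCCCCCCCCCCCCCCCCCCCCC | intermediate
6 | (4E)-5-methoxy-3,6-bis(trimethylsilyloxy)octacosa-2,4,6-triene (C2=C3 and C6=C7 as geometric mixtures) | CC=C(O[Si](C)(C)C)/C=C(/OC)C(O[Si](C)(C)C)=CCCCCCCCCCCCCCCCCCCCCC | intermediate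
7 | 2-henicosyl-6-methoxy-3-methylcyclohex-5-ene-1,4-dione (cis/trans mixture, racemic, formed in the flask in step 5) | CCCCCCCCCCCCCCCCCCCCCC1C(C)C(=O)C=C(OC)C1=O | intermediate
8 | 2-henicosyl-6-methoxy-3-methylbenzene-1,4-diol (formed in the flask in step 5) | CCCCCCCCCCCCCCCCCCCCCc1c(C)c(O)cc(OC)c1O | intermediate
9 | 2-henicosyl-6-methoxy-3-methylcyclohexa-2,5-diene-1,4-dione (2-henicosyl-6-methoxy-3-methyl-1,4-benzoquinone) | CCCCCCCCCCCCCCCCCCCCCC1=C(C)C(=O)C=C(OC)C1=O | target

Total step count: 5
Longest linear sequence: 5 steps (1 → 3 → 4 → 5 → 6 → 9)

Steps most likely to fail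

Step 5. The silyl enol ethers may be protodesilylated by the acidic oxidant before electron transfer, or the radical cation may be captured by nitrate or by a second molecule ahead of ring closure. The fallback sets out from 6 and returns at 9, and forms the same bond by a pericyclic ring closure. Heating 6 in degassed toluene at 110 °C with a trace of Et3N should bring about a thermal disrotatory 6π-electrocyclisation to 6-henicosyl-2-methoxy-5-methyl-1,4-bis(trimethylsilyloxy)cyclohexa-1,3-diene F1. DDQ (1.1 equiv, benzene, rt) should dehydrogenate this to 2-henicosyl-6-methoxy-3-methyl-1,4-bis(trimethylsilyloxy)benzene F2. Oxidative desilylation of F2 with (NH4)2Ce(NO3)6 in MeCN/H2O at 0 °C should then give 9.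

Step 4. The amide base or the first-formed enolate may add in conjugate fashion to the enedione, or the push–pull C4=C5 bond may rotate during enolisation. The fallback sets out from 5 and returns at 9 without any silyl intermediate. Slow addition of 5 to LiN(iPr)2 (2.3 equiv) in THF at −78 °C should give dilithium (4E)-5-methoxyoctacosa-2,4,6-triene-3,6-diolate F3. Oxidation in the same flask with anhydrous CuCl2 (4.5 equiv) in DMF, −78 °C → rt, then air (copper-mediated oxidative coupling of lithium enolates), should reach 9 through 7 and 8.

Step 3. The electron-rich furan or the product may be over-oxidised, and traces of acid may hydrolyse the enol ether or let the cis-enedione drift to the trans isomer. The fallback sets out from 4 and returns at 5, replacing oxygen-atom transfer by a cycloaddition–reduction sequence. Photooxygenation of 4 (O2, tetraphenylporphyrin, visible light, CH2Cl2, −78 °C) should give by [4+2] addition of singlet oxygen the racemic endoperoxide 1-docosyl-4-ethyl-6-methoxy-2,3,7-trioxabicyclo[2.2.1]hept-5-ene F4. Me2S at −78 → 0 °C should reduce F4 to 5.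

Further compounds
F1 | step 5 | 6-henicosyl-2-methoxy-5-methyl-1,4-bis(trimethylsilyloxy)cyclohexa-1,3-diene (cis/trans mixture, racemic) | CCCCCCCCCCCCCCCCCCCCCC1C(C)C(O[Si](C)(C)C)=CC(OC)=C1O[Si](C)(C)C
F2 | step 5 | 2-henicosyl-6-methoxy-3-methyl-1,4-bis(trimethylsilyloxy)benzene | CCCCCCCCCCCCCCCCCCCCCc1c(C)c(O[Si](C)(C)C)cc(OC)c1O[Si](C)(C)C
F3 | step 4 | dilithium (4E)-5-methoxyoctacosa-2,4,6-triene-3,6-diolate | [Li+].[Li+].CC=C([O-])/C=C(/OC)C([O-])=CCCCCCCCCCCCCCCCCCCCCC
F4 | step 3 | 1-docosyl-4-ethyl-6-methoxy-2,3,7-trioxabicyclo[2.2.1]hept-5-ene (racemic) | CCC12C=C(OC)C(CCCCCCCCCCCCCCCCCCCCCC)(OO1)O2
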